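**Plan**

- Retrosynthesis: the exocyclic C5=CH bond of the furanone is cut (aldol condensation) into a 3-aryltetronic acid and a chroman-6-carbaldehyde. The tetronic acid ring is cut at O1–C2 and C3–C4 into a methyl arylacetate and methyl glycolate. The pyran ring of the chroman is cut at C2–C3 and O1–C8a into 2',4'-difluoroacetophenone and acetone (chroman numbering O1, C2, C3, C4, C4a, C5–C8, C8a).
- Enabling feature: O1 sits on C8a, the ring carbon ortho to C4a. A temporary ketone at C4 is therefore both the enolate donor for the C2–C3 bond and the ortho activator that lets the new tertiary alkoxide displace fluoride at C8a. Being para to C7, it also lets the second fluoride be exchanged for the C7 oxygen before it is reduced away.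
- Forward order: the pyranone ring is closed first on the fluoroarene; C7–O exchange, C4 deoxygenation and C6 formylation then give the aldehyde. In parallel a bromophenol ester is O-allylated, prenylated, epoxidised and turned into the tetronic acid. The halves are joined by condensation and both allyl ethers are removed last.
- Stereochemistry: the only stereocentre, the (R)-oxirane carbon, comes from reagent-controlled Shi epoxidation of the prenyl group with the D-fructose-derived ketone. The Z alkene comes from thermodynamic control in the condensation.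

Key step: step 1

**Route**

Step 1
Reactants: 1 1-(2,4-difluorophenyl)ethanone; 2 acetone
Product: 5 7-fluoro-2,2-dimethylchroman-4-one, via lithium enolate 3 (not isolated), via lithium aldolate 4 (not isolated)
Conditions: LiN(SiMe3)2 (1.05 equiv), THF, −78 °C; acetone (2 equiv), −78 °C; then DMPU, −78 → 45 °C; aq. NH4Cl
Reagents that add atoms: acetone (2), CC(C)=O
Why: LiN(SiMe3)2 converts the methyl ketone into its kinetic lithium enolate 3, which adds to the carbonyl carbon of acetone (aldol addition, new C2–C3 bond) to give the tertiary lithium alkoxide 4; on warming in the presence of DMPU this alkoxide attacks the fluorine-bearing carbon C8a, which is activated by the ortho C4 carbonyl, and fluoride leaves (intramolecular SNAr, new O1–C8a bond). The closest known reaction types are the directed aldol addition of aryl methyl ketone enolates to ketones and the base-induced ring closure of 3-hydroxy-1-(2-fluorophenyl)alkan-1-ones to chroman-4-ones, run here as one domino sequence. The pyranone ring closes by a 6-exo-trig addition–elimination at the sp2 carbon C8a (attack on the C8a=C8 π bond), the charge of the Meisenheimer intermediate being taken up by the C4 carbonyl through C4a. No stereocentre is formed, so no stereocontrol is required. The step needs cross-aldol over self-condensation selectivity, which the preformed enolate at −78 °C and the excess of acetone should secure, and ortho over para fluoride selectivity, which the six-membered intramolecular delivery of the alkoxide secures. The aldol addition is reversible, but the irreversible loss of fluoride should drain the aldolate, so that retro-aldol cleavage only returns material to the productive equilibrium.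

Step 2
Reactants: 5 7-fluoro-2,2-dimethylchroman-4-one; 6 allyl alcohol
Product: 8 7-(allyloxy)-2,2-dimethylchroman-4-one, via sodium allyloxide 7 (not isolated)
Conditions: NaH (1.5 equiv), allyl alcohol (3 equiv), DMF, 0 → 60 °C; aq. NH4Cl
Reagents that add atoms: allyl alcohol (6), C=CCO
Why: SNAr, in which the remaining fluoride at C7 is para to the C4 carbonyl so that sodium allyloxide 7 displaces it by addition–elimination and brings in the C7 oxygen already protected, while the excess alcohol keeps ketone enolisation reversible and any ring-opened enone phenoxide should reclose by oxa-Michael addition.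

Step 3
Reactants: 8 7-(allyloxy)-2,2-dimethylchroman-4-one
Product: 10 7-(allyloxy)-2,2-dimethylchroman, via chroman-4-ol 9 (not isolated)
Conditions: Et3SiH (3 equiv), CF3CO2H, CH2Cl2, 0 °C → rt
Reagents that add atoms: none
Why: Ionic hydrogenation, in which the protonated aryl ketone takes hydride from Et3SiH to give benzylic alcohol 9, which ionises in CF3CO2H to a cation stabilised by the para C7 oxygen and the ortho O1 and is reduced a second time, removing the helper carbonyl, while allyl aryl ethers and unactivated terminal alkenes are inert to these conditions at room temperature.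

Step 4
Reactants: 10 7-(allyloxy)-2,2-dimethylchroman; 11 N,N-dimethylformamide
Product: 14 7-(allyloxy)-2,2-dimethylchroman-6-carbaldehyde, via chloroiminium salt 12 (not isolated), via aryl iminium salt 13 (not isolated)
Conditions: POCl3 (1.5 equiv), DMF, 0 → 70 °C; then aq. NaOAc, rt
Reagents that add atoms: N,N-dimethylformamide (11), CN(C)C=O; water, O
Why: Vilsmeier–Haack formylation, in which chloroiminium 12 attacks C6, the position para to O1 and ortho to the C7 ether (C8 lies between two oxygens and is hindered, C5 is not activated), and aqueous work-up hydrolyses iminium 13 to the aldehyde.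

Step 5
Reactants: 15 methyl 2-(3-bromo-4-hydroxyphenyl)acetate; 16 allyl bromide
Product: 17 methyl 2-[4-(allyloxy)-3-bromophenyl]acetate
Conditions: K2CO3, acetone, reflux
Reagents that add atoms: allyl bromide (16), C=CCBr
Why: Williamson ether synthesis, in which K2CO3 deprotonates only the phenol and not the ester α-CH2, and the phenoxide is alkylated on oxygen by the allylic bromide.

Step 6
Reactants: 17 methyl 2-[4-(allyloxy)-3-bromophenyl]acetate; 18 1-bromo-3-methylbut-2-ene (prenyl bromide)
Product: 20 methyl 2-[4-(allyloxy)-3-(3-methylbut-2-en-1-yl)phenyl]acetate, via prenylzinc bromide 19 (not isolated)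
Conditions: 18, Zn dust, LiCl, THF, 0 °C → rt; then 17, Pd(OAc)2 (2 mol %), CPhos (4 mol %), THF, rt
Reagents that add atoms: 1-bromo-3-methylbut-2-ene (18), CC(C)=CCBr
Why: Linear-selective Negishi cross-coupling of an allylic zinc reagent, in which zerovalent palladium inserts into the C–Br bond, transmetalation from zinc is fast and the bulky CPhos ligand favours reductive elimination from the less hindered σ-prenyl complex to give the prenyl and not the 1,1-dimethylallyl arene, the fast transmetalation being expected to outrun 5-exo carbopalladation of the O-allyl alkene while the ester is inert to the organozinc at room temperature.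

Step 7
Reactants: 20 methyl 2-[4-(allyloxy)-3-(3-methylbut-2-en-1-yl)phenyl]acetate
Product: 21 methyl 2-[4-(allyloxy)-3-{[(2R)-3,3-dimethyloxiran-2-yl]methyl}phenyl]acetate
Conditions: D-fructose-derived Shi ketone (30 mol %), KHSO5 (as the triple salt 2KHSO5·KHSO4·K2SO4), K2CO3, Bu4NHSO4, aq. Na2B4O7/Na2EDTA buffer (pH 10.5), MeCN–CH2(OMe)2, 0 °C
Reagents that add atoms: potassium peroxymonosulfate, [K+].[O-]S(=O)(=O)OO
Why: Shi asymmetric epoxidation, in which the chiral dioxirane formed from the D-fructose-derived ketone and KHSO5 transfers oxygen through a spiro transition state to one face of the electron-rich trisubstituted prenyl alkene, which by the established sense for trans- and trisubstituted alkenes should give the (2R)-epoxide under reagent control, while the monosubstituted allyl ether alkene reacts far more slowly and the basic buffer protects the epoxide from acid.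

Step 8
Reactants: 21 methyl 2-[4-(allyloxy)-3-{[(2R)-3,3-dimethyloxiran-2-yl]methyl}phenyl]acetate; 22 methyl glycolate
Product: 24 3-[4-(allyloxy)-3-{[(2R)-3,3-dimethyloxiran-2-yl]methyl}phenyl]-4-hydroxyfuran-2(5H)-one, via glycolate diester 23 (not isolated)
Conditions: KOtBu (2.2 equiv), DMF, 0 °C → rt; then cold aq. KH2PO4 (pH ≈ 4), EtOAc; used at once
Reagents that add atoms: methyl glycolate (22), COC(=O)CO
Why: Tandem transesterification/Dieckmann condensation, a sequence known for methyl arylacetates, in which potassium glycolate exchanges with the methyl ester to give diester 23, whose arylacetate enolate attacks the glycolate ester carbonyl to close the five-membered ring as the stabilised tetronate, while the hindered trisubstituted epoxide should not be opened by the bulky base at or below room temperature and the mild work-up keeps it intact.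

Step 9
Reactants: 24 3-[4-(allyloxy)-3-{[(2R)-3,3-dimethyloxiran-2-yl]methyl}phenyl]-4-hydroxyfuran-2(5H)-one; 14 7-(allyloxy)-2,2-dimethylchroman-6-carbaldehyde
Product: 26 (5Z)-3-[4-(allyloxy)-3-{[(2R)-3,3-dimethyloxiran-2-yl]methyl}phenyl]-5-{[7-(allyloxy)-2,2-dimethylchroman-6-yl]methylidene}-4-hydroxyfuran-2(5H)-one, via aldol adduct 25 (not isolated)
Conditions: DBU (3 equiv), MeCN, 60 °C; then cold aq. KH2PO4
Reagents that add atoms: none
Why: Vinylogous aldol condensation of a 3-aryltetronic acid with an aromatic aldehyde, in which DBU generates the C5 nucleophile of the tetronate, addition to the aldehyde gives aldol 25 and E1cB loss of water gives the conjugated alkylidene as the thermodynamically preferred Z isomer (aryl group syn to the ring oxygen, avoiding allylic strain against the C4 oxygen), while the two allyl ethers keep both phenols masked so that no phenoxide can open the epoxide.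

Step 10
Reactants: 26 (5Z)-3-[4-(allyloxy)-3-{[(2R)-3,3-dimethyloxiran-2-yl]methyl}phenyl]-5-{[7-(allyloxy)-2,2-dimethylchroman-6-yl]methylidene}-4-hydroxyfuran-2(5H)-one
Product: 27 (5Z)-3-(3-{[(2R)-3,3-dimethyloxiran-2-yl]methyl}-4-hydroxyphenyl)-4-hydroxy-5-[(7-hydroxy-2,2-dimethylchroman-6-yl)methylidene]furan-2(5H)-one
Conditions: Pd(PPh3)4 (5 mol %), morpholine (10 equiv), THF, rt; then cold aq. KH2PO4 (pH ≈ 4)
Reagents that add atoms: none
Why: Tsuji–Trost-type deallylation, in which zerovalent palladium ionises each aryl allyl ether to a π-allyl complex that is intercepted by morpholine, so that both phenols are released without acid or strong base, the tetronic acid is held as its morpholinium salt, and neither the epoxide, the exocyclic alkene nor the stereocentre should be affected.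

**Compound list**

1 | 1-(2,4-difluorophenyl)ethanone | CC(=O)c1ccc(F)cc1F | starting material
2 | acetone | CC(C)=O | starting material
3 | lithium 1-(2,4-difluorophenyl)ethenolate | [Li+].[O-]C(=C)c1ccc(F)cc1F | intermediate
4 | lithium 4-(2,4-difluorophenyl)-2-methyl-4-oxobutan-2-olate | [Li+].CC(C)([O-])CC(=O)c1ccc(F)cc1F | intermediate
5 | 7-fluoro-2,2-dimethylchroman-4-one | CC1(C)CC(=O)c2ccc(F)cc2O1 | intermediate
6 | allyl alcohol | C=CCO | starting material
7 | sodium prop-2-en-1-olate | [Na+].[O-]CC=C | intermediate
8 | 7-(allyloxy)-2,2-dimethylchroman-4-one | C=CCOc1ccc2c(c1)OC(C)(C)CC2=O | intermediate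
9 | 7-(allyloxy)-2,2-dimethylchroman-4-ol (racemic) | C=CCOc1ccc2c(c1)OC(C)(C)CC2O | intermediate
10 | 7-(allyloxy)-2,2-dimethylchroman | C=CCOc1ccc2c(c1)OC(C)(C)CC2 | intermediate
11 | N,N-dimethylformamide | CN(C)C=O | starting material
12 | (chloromethylidene)dimethyliminium dichlorophosphate | C[N+](C)=CCl.[O-]P(Cl)(Cl)=O | intermediate
13 | N-{[7-(allyloxy)-2,2-dimethylchroman-6-yl]methylidene}-N-methylmethanaminium dichlorophosphate | C=CCOc1cc2c(cc1C=[N+](C)C)CCC(C)(C)O2.[O-]P(Cl)(Cl)=O | intermediate
14 | 7-(allyloxy)-2,2-dimethylchroman-6-carbaldehyde | C=CCOc1cc2c(cc1C=O)CCC(C)(C)O2 | intermediate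
15 | methyl 2-(3-bromo-4-hydroxyphenyl)acetate | COC(=O)Cc1ccc(O)c(Br)c1 | starting material
16 | allyl bromide | C=CCBr | starting material
17 | methyl 2-[4-(allyloxy)-3-bromophenyl]acetate | COC(=O)Cc1ccc(OCC=C)c(Br)c1 | intermediate
18 | 1-bromo-3-methylbut-2-ene | CC(C)=CCBr | starting material
19 | (3-methylbut-2-en-1-yl)zinc bromide | CC(C)=CC[Zn]Br | intermediate
20 | methyl 2-[4-(allyloxy)-3-(3-methylbut-2-en-1-yl)phenyl]acetate | COC(=O)Cc1ccc(OCC=C)c(CC=C(C)C)c1 | intermediate
21 | methyl 2-[4-(allyloxy)-3-{[(2R)-3,3-dimethyloxiran-2-yl]methyl}phenyl]acetate | COC(=O)Cc1ccc(OCC=C)c(C[C@H]2OC2(C)C)c1 | intermediate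
22 | methyl glycolate | COC(=O)CO | starting material
23 | 2-methoxy-2-oxoethyl 2-[4-(allyloxy)-3-{[(2R)-3,3-dimethyloxiran-2-yl]methyl}phenyl]acetate | COC(=O)COC(=O)Cc1ccc(OCC=C)c(C[C@H]2OC2(C)C)c1 | intermediate
24 | 3-[4-(allyloxy)-3-{[(2R)-3,3-dimethyloxiran-2-yl]methyl}phenyl]-4-hydroxyfuran-2(5H)-one | O=C1OCC(O)=C1c1ccc(OCC=C)c(C[C@H]2OC2(C)C)c1 | intermediate
25 | 3-[4-(allyloxy)-3-{[(2R)-3,3-dimethyloxiran-2-yl]methyl}phenyl]-5-{[7-(allyloxy)-2,2-dimethylchroman-6-yl](hydroxy)methyl}-4-hydroxyfuran-2(5H)-one (two new centres unassigned) | OC(c1cc2CCC(C)(C)Oc2cc1OCC=C)C1OC(=O)C(c2ccc(OCC=C)c(C[C@H]3OC3(C)C)c2)=C1O | intermediate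
26 | (5Z)-3-[4-(allyloxy)-3-{[(2R)-3,3-dimethyloxiran-2-yl]methyl}phenyl]-5-{[7-(allyloxy)-2,2-dimethylchroman-6-yl]methylidene}-4-hydroxyfuran-2(5H)-one | C=CCOc1cc2OC(C)(C)CCc2cc1/C=C3\OC(=O)C(c4ccc(OCC=C)c(C[C@H]5OC5(C)C)c4)=C3O | intermediate
27 | (5Z)-3-(3-{[(2R)-3,3-dimethyloxiran-2-yl]methyl}-4-hydroxyphenyl)-4-hydroxy-5-[(7-hydroxy-2,2-dimethylchroman-6-yl)methylidene]furan-2(5H)-one | CC1(C)CCc2cc(/C=C3\OC(=O)C(c4ccc(O)c(C[C@H]5OC5(C)C)c4)=C3O)c(O)cc2O1 | target

**Step count**

Total: 10 steps. Longest linear sequence: 6 steps (steps 1–4, 9, 10; the second branch, steps 5–8, 9, 10, is equally long).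

**Steps most likely to fail**

1. Step 1. The lithium aldolate may revert to enolate and acetone, or lose water, faster than it closes onto C8a, and the alkoxide may attack the para fluoride of a second molecule. Fallback: the ring oxygen is taken from a phenol and the other C–O bond of the pyranone is formed instead. The fallback sets out from acetone 2, which is condensed with purchased 1-(4-fluoro-2-hydroxyphenyl)ethanone F1 (pyrrolidine, MeOH, reflux; Kabbe-type condensation). This passes through the enone 1-(4-fluoro-2-hydroxyphenyl)-3-methylbut-2-en-1-one F2 (not isolated), whose phenoxide closes by oxa-Michael addition, and comes back to the route at 5.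

2. Step 8. Alkoxide may open the epoxide, KOtBu in DMF may isomerise the allyl ether to a propenyl ether, and the acidic work-up may hydrolyse the epoxide. Fallback: stepwise ring construction with a non-nucleophilic base at low temperature. It sets out from 21: saponification (LiOH, THF–H2O, 0 °C) gives 2-[4-(allyloxy)-3-{[(2R)-3,3-dimethyloxiran-2-yl]methyl}phenyl]acetic acid F3, handled as its caesium salt without acidification. O-Alkylation with methyl bromoacetate (Cs2CO3, DMF, rt) gives the glycolate diester 23, now isolated, and Dieckmann condensation with LiN(SiMe3)2 (2.2 equiv, THF, −78 → 0 °C) comes back to the route at 24.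

3. Step 10. The phenol set free next to the oxirane may attack it (ring closure to a dihydrobenzofuran or chromanol), the π-allyl complex may allylate the tetronate at carbon, or cleavage of the second ether may stall. Fallback: allyl-to-propenyl isomerisation followed by neutral enol ether cleavage, with no amine and no π-allyl transfer. It sets out from 26: [Ir(cod)(PMePh2)2]PF6 (activated with H2), THF, rt should give (5Z)-4-hydroxy-3-[3-{[(2R)-3,3-dimethyloxiran-2-yl]methyl}-4-{[(1E)-prop-1-en-1-yl]oxy}phenyl]-5-{[2,2-dimethyl-7-{[(1E)-prop-1-en-1-yl]oxy}chroman-6-yl]methylidene}furan-2(5H)-one F4. HgCl2/HgO in acetone–H2O at rt then cleaves both enol ethers and comes back to the route at target 27.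

Further compounds
F1 | step 1 | 1-(4-fluoro-2-hydroxyphenyl)ethanone (purchased) | CC(=O)c1ccc(F)cc1O
F2 | step 1 | 1-(4-fluoro-2-hydroxyphenyl)-3-methylbut-2-en-1-one | CC(C)=CC(=O)c1ccc(F)cc1O
F3 | step 8 | 2-[4-(allyloxy)-3-{[(2R)-3,3-dimethyloxiran-2-yl]methyl}phenyl]acetic acid | OC(=O)Cc1ccc(OCC=C)c(C[C@H]2OC2(C)C)c1
F4 | step 10 | (5Z)-4-hydroxy-3-[3-{[(2R)-3,3-dimethyloxiran-2-yl]methyl}-4-{[(1E)-prop-1-en-1-yl]oxy}phenyl]-5-{[2,2-dimethyl-7-{[(1E)-prop-1-en-1-yl]oxy}chroman-6-yl]methylidene}furan-2(5H)-one | C/C=C/Oc1cc2OC(C)(C)CCc2cc1/C=C3\OC(=O)C(c4ccc(O/C=C/C)c(C[C@H]5OC5(C)C)c4)=C3O
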